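One mole of Z in the flask counts one exchange done, whichever step made it.

X 0.10 M (fed, over 6.0 s); L 36 mM (held); time 15 min

- which holds at 15 min: what has brought the reaction to rest, or that it has not come to rest (all of X has reacted / it is still moving / forward and back rates have come level)
- conversion of X at 15 min
- amount of E at 15 min, in percent of the X charged
- amount of J at 15 min, in percent of the X charged

- at the start none of Q is dissolved
- the reaction counts as stopped when no species that holds the X changes by six tenths of a point or more over the second half of the time
- run time (flask): 15 min

    E + Q ⇌ Z + D (K1 = 3.66, k1 = 7.57 /M/s)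
    X + Q ⇌ Z + G (K2 = 32, k2 = 5.66 /M/s)
    L ⇌ Q, rate k3*(csat - [Q]) (k3 = 3.16 /s, csat = 36 mM)
    G + Q ⇌ Z + J (K4 = 8.16, k4 = 4.36 /M/s)
    J + Q ⇌ Z + E (K5 = 5.51, k5 = 19.0 /M/s)

The complex climbs a ladder from X to G, J, E and D, and each rung takes one Q and gives one Z. While X runs in over 6.0 s, cQ starts from nothing. The gas can deliver 0.114 M/s, while step 2 takes 0.0204 M/s with the whole charge present and cQ at csat, so uptake is the faster. Q also refills in about 0.316 s, less than the 1.2 s forward half-life of Q by step 2.

With cQ near csat, each rung runs pseudo-first-order. Step 4 has the smallest forward constant, yet its forward time of 6.37 s is far shorter than 15 min. Meanwhile Z stays in the flask, and the back steps grow with cZ.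

So I expect rest by balance, and I solve that end. At rest the uptake is zero, so cQ equals csat, and each rung stands at K times cQ/cZ. I try 2 exchanges per X. That gives cQ/cZ of 0.180, and the ladder's shares at that ratio average 2.40. Feeding that back gives a ratio of 0.150 and an average of 2.18. A straight line through these two trials crosses at 2.26. This is the exchange number: moles of Z set free per mole of X charged, at rest. Its ratio is 0.160. From that I reckon X at 4.55%, J at 30.2% and E at 26.5%.

The forecast says forward and back rates have come level, with conversion 95.5%, E 26.6% and J 30.2%, holding that “the closed-in Z leaves the whole ladder at equilibrium”. My shares lie close to these.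

The simulation gives forward and back rates have come level, with conversion 95.5%, E 26.6% and J 30.2%. The 4.5% of X left at 15.0 min is an equilibrium share, and a reading at 150 min changes nothing.

This flask reads cZ 0.225 M, or 2.25 per X, against my 2.26. Now take the neighbour flask, charged with 0.17 M of X, the time and the other settings held. Starting from 2.26, the ratio 0.0938 gives 1.62. Then 0.131 gives 2.01. The line crosses at 1.86, a ratio of 0.114, so I reckon X left in the neighbour flask at 9.07%. The neighbour flask ends with cZ 0.314 M and X at 8.96%.

The rate constants are those of an exercise; the result is computed.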